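**Plan**

- Retrosynthesis: the ring B aryl–allyl C–C bond is cut first (allyl traced back to bromine), then the C7–OAc bond (back to a C7 methylene), then the C8–O bond to ring B, and last the ring A–C7 bond.
- Forward: the Grignard reagent of ring A opens (R)-propylene oxide to give the C7–C8–C9 chain, a Mitsunobu reaction attaches the ring B phenol to C8, anodic oxidation turns one C7–H into C7–OAc, and a Stille coupling exchanges the ring B bromine for allyl. No ring is formed at any stage.
- Enabling feature: C7 is benzylic to ring A (3,4-dimethoxyphenyl), whose para-methoxy group makes a C7 cation accessible. Its neighbour C8 carries methyl C9 and the oxygen of ring B (2,6-dimethoxy-4-substituted phenoxy), which can steer acetate to one face.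
- Stereochemistry: C8 comes from (R)-propylene oxide and is inverted once, in the Mitsunobu step, to 8S. C7 (R, erythro) is set by 1,2-induction from C8 when acetate captures the planar C7 cation.

Key step: step 3

Remark: lignan numbering is used (C7 is the benzylic carbon on ring A, C8 the ether-bearing carbon, C9 the methyl group); the stereodescriptors of the given structure correspond to the erythro 7R,8S isomer.

**Route**

Step 1
Reactants: 1 4-bromoveratrole; 2 (R)-propylene oxide
Product: 4 (R)-1-(3,4-dimethoxyphenyl)propan-2-ol, via 3,4-dimethoxyphenylmagnesium bromide 3 (not isolated)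
Conditions: Mg, THF, 40 °C; then CuI (10 mol %), 2, THF, −30 to 0 °C; then H2O
Reagents that add atoms: none
Why: Copper-catalysed ring opening of a terminal epoxide by an aryl Grignard reagent is an SN2 attack at the unsubstituted CH2, so no bond at the stereocentre is broken and the R configuration of 2 should pass unchanged into the secondary alcohol.

Step 2
Reactants: 4 (R)-1-(3,4-dimethoxyphenyl)propan-2-ol; 5 4-bromo-2,6-dimethoxyphenol
Product: 6 (S)-5-bromo-2-[1-(3,4-dimethoxyphenyl)propan-2-yloxy]-1,3-dimethoxybenzene
Conditions: PPh3, DIAD, THF, 0 °C to rt
Reagents that add atoms: none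
Why: In the Mitsunobu reaction the secondary alcohol is activated as an alkoxyphosphonium ion and displaced by the acidic phenol in an SN2 process with inversion, which should turn the R carbinol into the 8S aryl ether while the aryl bromide stays inert.

Step 3
Reactants: 6 (S)-5-bromo-2-[1-(3,4-dimethoxyphenyl)propan-2-yloxy]-1,3-dimethoxybenzene; 7 acetic acid (also the solvent)
Product: 8 (1R,2S)-2-(4-bromo-2,6-dimethoxyphenoxy)-1-(3,4-dimethoxyphenyl)propyl acetate
Conditions: undivided cell, graphite anode, Pt cathode, NaOAc (0.5 M), glacial AcOH, constant current 5 mA cm−2, 2.0–2.2 F mol−1, 20 °C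
Reagents that add atoms: none
Why: Proposed new method: at the graphite anode ring A, the more electron-rich arene, should lose one electron, acetate should remove a C7 proton from the radical cation, and a second electron transfer should give the planar C7 cation, stabilised as a quinone-methide-like oxocarbenium ion by the para-methoxy group, which acetate captures to form the C7–O bond. The closest known reaction type is the anodic side-chain acetoxylation of alkoxy-substituted alkylarenes in AcOH/NaOAc, while the 1,2-induction is reasoned from the erythro-selective addition of oxygen nucleophiles to beta-aryl ether quinone methides. No ring is closed, so no mode of closure arises. The new C7 stereocentre should be controlled by the 8S centre: in the preferred rotamer of the cation the C8–O bond lies parallel to the vacant orbital (partial bridging by the ring B oxygen), H8 points toward ring A and methyl C9 toward H7 to relieve allylic 1,3-strain, so acetate should enter anti to the aryloxy group and give the erythro 7R,8S acetate whichever C7 hydrogen was removed. The step needs site selectivity for C7 and for ring A, which the substrate secures because ring A holds the only benzylic hydrogens and ring B, carrying bromine in place of an oxidisable allyl group and a central oxygen twisted out of conjugation, is the harder arene to oxidise. It also needs to stop at the monoacetate, which the electron-withdrawing acetoxy group should secure by raising the oxidation potential of 8 above that of 6.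

Step 4
Reactants: 8 (1R,2S)-2-(4-bromo-2,6-dimethoxyphenoxy)-1-(3,4-dimethoxyphenyl)propyl acetate; 9 allyltributylstannane
Product: 10 Maceneolignan H, (1R,2S)-2-(4-allyl-2,6-dimethoxyphenoxy)-1-(3,4-dimethoxyphenyl)propyl acetate
Conditions: Pd(PPh3)4 (5 mol %, zerovalent palladium), degassed toluene, 100 °C
Reagents that add atoms: none
Why: In this Stille coupling zerovalent palladium inserts into the aryl C–Br bond, the allyl group is transferred from tin and reductive elimination gives the allylarene, and under these neutral, base-free conditions the secondary benzylic acetate, the aryl ether and both stereocentres should remain untouched.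

**Compound list**

1 | 4-bromoveratrole (4-bromo-1,2-dimethoxybenzene) | COc1ccc(Br)cc1OC | starting material
2 | (R)-propylene oxide | C[C@@H]1CO1 | starting material
3 | 3,4-dimethoxyphenylmagnesium bromide | COc1ccc([Mg]Br)cc1OC | intermediate
4 | (R)-1-(3,4-dimethoxyphenyl)propan-2-ol | C[C@@H](O)Cc1ccc(OC)c(OC)c1 | intermediate
5 | 4-bromo-2,6-dimethoxyphenol | COc1cc(Br)cc(OC)c1O | starting material
6 | (S)-5-bromo-2-[1-(3,4-dimethoxyphenyl)propan-2-yloxy]-1,3-dimethoxybenzene | COc1cc(Br)cc(OC)c1O[C@@H](C)Cc1ccc(OC)c(OC)c1 | intermediate
7 | acetic acid | CC(=O)O | starting material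
8 | (1R,2S)-2-(4-bromo-2,6-dimethoxyphenoxy)-1-(3,4-dimethoxyphenyl)propyl acetate | COc1cc(Br)cc(OC)c1O[C@@H](C)[C@H](OC(C)=O)c1ccc(OC)c(OC)c1 | intermediate
9 | allyltributylstannane | C=CC[Sn](CCCC)(CCCC)CCCC | starting material
10 | Maceneolignan H, (1R,2S)-2-(4-allyl-2,6-dimethoxyphenoxy)-1-(3,4-dimethoxyphenyl)propyl acetate | C=CCc1cc(OC)c(O[C@@H](C)[C@H](OC(C)=O)c2ccc(OC)c(OC)c2)c(OC)c1 | target

**Count**

Total step count: 4. Longest linear sequence: 4 steps (1 → 4 → 6 → 8 → 10).

**Steps most likely to fail**

Step 3 (anodic acetoxylation). Three things may go wrong:
- Acetate may capture the planar C7 cation with poor facial selectivity, and the ratio may erode further if the benzylic acetate re-ionises in the medium.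
- Ring A may undergo nuclear acetoxylation or over-oxidation to the C7 ketone.
- The cation may lose H8 to give an enol ether.

Fallback with known chemistry: setting out from 6, oxidation of the C7 methylene with DDQ in wet CH2Cl2 would give the ketone (S)-2-(4-bromo-2,6-dimethoxyphenoxy)-1-(3,4-dimethoxyphenyl)propan-1-one F1. Chelation-controlled reduction with Zn(BH4)2 in Et2O at −20 °C, where zinc ties the carbonyl oxygen to the ring B ether oxygen and hydride arrives from the face of H8, should give the erythro alcohol (1R,2S)-2-(4-bromo-2,6-dimethoxyphenoxy)-1-(3,4-dimethoxyphenyl)propan-1-ol F2. Acetylation (Ac2O, pyridine, DMAP, CH2Cl2, 0 °C) comes back to the route at 8.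

Step 2 (Mitsunobu etherification). Displacement by the doubly ortho-substituted phenol may be slow. That would allow elimination from the alkoxyphosphonium ion to the conjugated propenylarene, alkylation of the reduced azodicarboxylate, or participation of ring A (phenonium bridging) that erodes the inversion.

Fallback: setting out from 4, mesylation (MsCl, Et3N, CH2Cl2, 0 °C) would give, with retention, (R)-1-(3,4-dimethoxyphenyl)propan-2-yl methanesulfonate F3. SN2 displacement by the cesium phenoxide of 5 (Cs2CO3, DMF, 50 °C) would then invert C8 and come back to the route at 6.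

Step 4 (Stille allylation). Oxidative addition into the electron-rich aryl bromide may be sluggish, and at the temperature then required the allyl double bond may migrate into conjugation with ring B or the benzylic acetate may ionise.

Fallback: the polarity of the coupling is reversed. Setting out from 8, Miyaura borylation (bis(pinacolato)diboron, Pd(dppf)Cl2, KOAc, dioxane, 80 °C) would give the aryl boronate (1R,2S)-1-(3,4-dimethoxyphenyl)-2-[2,6-dimethoxy-4-(4,4,5,5-tetramethyl-1,3,2-dioxaborolan-2-yl)phenoxy]propyl acetate F4. Palladium-catalysed allylation of this boronate with allyl bromide (Pd(PPh3)4, CsF, THF, 60 °C) would come back to the route at the target 10.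

**Further compounds**

F1 | step 3 | (S)-2-(4-bromo-2,6-dimethoxyphenoxy)-1-(3,4-dimethoxyphenyl)propan-1-one | COc1cc(Br)cc(OC)c1O[C@@H](C)C(=O)c1ccc(OC)c(OC)c1
F2 | step 3 | (1R,2S)-2-(4-bromo-2,6-dimethoxyphenoxy)-1-(3,4-dimethoxyphenyl)propan-1-ol | COc1cc(Br)cc(OC)c1O[C@@H](C)[C@H](O)c1ccc(OC)c(OC)c1
F3 | step 2 | (R)-1-(3,4-dimethoxyphenyl)propan-2-yl methanesulfonate | C[C@@H](OS(C)(=O)=O)Cc1ccc(OC)c(OC)c1
F4 | step 4 | (1R,2S)-1-(3,4-dimethoxyphenyl)-2-[2,6-dimethoxy-4-(4,4,5,5-tetramethyl-1,3,2-dioxaborolan-2-yl)phenoxy]propyl acetate | COc1cc(B2OC(C)(C)C(C)(C)O2)cc(OC)c1O[C@@H](C)[C@H](OC(C)=O)c1ccc(OC)c(OC)c1
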